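**Retrosynthetic overview**
- The target comes from its 2,3-saturated dihydroxy ketone by Saegusa desaturation, and that ketone comes from a benzyl-protected enone carrying a C1′ allylic acetate by one hydrogenation/hydrogenolysis.
- Key disconnection C5–C1′: Pd-catalysed asymmetric allylic alkylation of the C5 dienolate of a 4,5-bis(benzyloxy)cyclopentenone with a C15 allylic gem-diacetate. This sets C5 and C1′ and brings in the acetate.
- Ring fragment: (R)-4-hydroxycyclopentenone (C4 bought), O-benzylation, α′-hydroxylation, O-benzylation.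
- Chain fragment: C7 + C7 Cu-catalysed coupling, Ru cross-metathesis with crotonaldehyde, acylal formation.
- Ring order: the only ring is bought and carried through. Its C2=C3 bond is consumed in the hydrogenation and reinstalled in the last step.

Assumption: (R)-4-hydroxycyclopent-2-en-1-one is bought as the single enantiomer, and the (S,S)-Trost ligand is taken to give 1′S in step 7 (if the sense is opposite, the (R,R)-ligand is used and nothing else changes).

**Route**

Step 1
Reactants: 1 (R)-4-hydroxycyclopent-2-en-1-one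
Product: 2 (R)-4-(benzyloxy)cyclopent-2-en-1-one
Conditions: BnOC(=NH)CCl3, TfOH (5 mol%), CH2Cl2–cyclohexane, 0 °C → rt
Reagents that add atoms: benzyl 2,2,2-trichloroacetimidate, N=C(OCc1ccccc1)C(Cl)(Cl)Cl
Why: Acid-catalysed trichloroacetimidate O-benzylation needs no base, so the β-alkoxy enone neither eliminates nor racemises and C4 is carried through unchanged.

Step 2
Reactants: 2 (R)-4-(benzyloxy)cyclopent-2-en-1-one
Product: 4 (4S,5R)-4-(benzyloxy)-5-hydroxycyclopent-2-en-1-one, via sodium dienolate 3 (not isolated)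
Conditions: NaHMDS, THF, −78 °C; Davis oxaziridine, −78 °C; AcOH quench
Reagents that add atoms: 3-phenyl-2-(phenylsulfonyl)oxaziridine (Davis oxaziridine), O=S(=O)(c1ccccc1)N1OC1c1ccccc1
Why: Davis enolate α′-hydroxylation: C5 is the only enolisable position and the oxaziridine attacks anti to the C4 benzyloxy group to give the trans ketol (this C5 centre is erased again in step 7).

Step 3
Reactants: 4 (4S,5R)-4-(benzyloxy)-5-hydroxycyclopent-2-en-1-one
Product: 5 (4S,5R)-4,5-bis(benzyloxy)cyclopent-2-en-1-one
Conditions: BnOC(=NH)CCl3, TfOH (5 mol%), CH2Cl2–cyclohexane, 0 °C → rt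
Reagents that add atoms: benzyl 2,2,2-trichloroacetimidate, N=C(OCc1ccccc1)C(Cl)(Cl)Cl
Why: The same acid-catalysed imidate benzylation gives an ether that, unlike a silyl group, cannot migrate between the two oxygens of the later enediolate and is removed in the hydrogenation step.

Step 4
Reactants: 6 1-bromoheptane; 7 7-bromohept-1-ene
Product: 9 tetradec-1-ene, via heptylmagnesium bromide 8 (not isolated)
Conditions: Mg, THF, rt; then 7, Li2CuCl4 (3 mol%), THF–NMP, 0 °C → rt
Reagents that add atoms: none
Why: Kochi Cu-catalysed sp3–sp3 cross-coupling of a primary Grignard reagent with a primary bromide; the terminal alkene is inert.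

Step 5
Reactants: 9 tetradec-1-ene; 10 (E)-but-2-enal
Product: 11 (E)-pentadec-2-enal
Conditions: Hoveyda–Grubbs II (2 mol%), 10 (5 equiv), CH2Cl2, 40 °C
Reagents that add atoms: none
Why: Ru-catalysed olefin cross-metathesis of a terminal alkene with excess crotonaldehyde gives the E-enal under thermodynamic control.

Step 6
Reactants: 11 (E)-pentadec-2-enal; 12 acetic anhydride
Product: 13 (E)-pentadec-2-ene-1,1-diyl diacetate
Conditions: FeCl3 (2 mol%), Ac2O (3 equiv), CH2Cl2, 0 °C
Reagents that add atoms: none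
Why: Lewis-acid-catalysed acylal formation: Ac2O adds 1,2 across the aldehyde C=O and the conjugated alkene is untouched.

Step 7
Reactants: 5 (4S,5R)-4,5-bis(benzyloxy)cyclopent-2-en-1-one; 13 (E)-pentadec-2-ene-1,1-diyl diacetate
Product: 16 (4S,5R)-5-[(1S,2E)-1-acetoxypentadec-2-en-1-yl]-4,5-bis(benzyloxy)cyclopent-2-en-1-one, via lithium dienolate 14 (not isolated), via chlorozinc dienolate 15 (not isolated)
Conditions: LiHMDS, THF, −78 °C; ZnCl2; then 13, [Pd(η3-C3H5)Cl]2 (2.5 mol%), (S,S)-DACH-phenyl Trost ligand (7.5 mol%), THF, −78 → −20 °C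
Reagents that add atoms: none
Why: Proposed new method: Pd(0)/Trost ligand ionises one enantiotopic acetate of acylal 13 to a 1-acetoxy-3-alkyl π-allyl, and the O,O-chelated zinc dienolate of 5 (only C5 can be enolised; O-allylation is reversible because the mixed acylal re-ionises) attacks the acetoxy-bearing terminus from the face anti to the C4 benzyloxy group, so C5 is set by the substrate (side chain trans to C4–O) and C1′ by the ligand while the acetate is installed in the same step; the closest known reactions are Trost's asymmetric allylic alkylation of gem-diacetates with malonates or azlactones and Kazmaier's Pd-allylation of chelated zinc ester enolates, neither shown with a non-stabilised α-alkoxy ketone dienolate.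

Step 8
Reactants: 16 (4S,5R)-5-[(1S,2E)-1-acetoxypentadec-2-en-1-yl]-4,5-bis(benzyloxy)cyclopent-2-en-1-one
Product: 18 (2R,3S)-2-[(1S)-1-acetoxypentadecyl]-2,3-dihydroxycyclopentan-1-one, via saturated bis(benzyl ether) ketone 17 (not isolated)
Conditions: H2 (1 atm), PtO2 (5 mol%), EtOAc, rt; then Pd(OH)2/C, H2 (1 atm), EtOAc–EtOH, rt
Reagents that add atoms: none
Why: Heterogeneous hydrogenation: Pt saturates both C=C bonds with little allylic C–O hydrogenolysis, after which Pearlman's catalyst cleaves both benzyl ethers; no stereocentre is involved.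

Step 9
Reactants: 18 (2R,3S)-2-[(1S)-1-acetoxypentadecyl]-2,3-dihydroxycyclopentan-1-one
Product: 21 (4S,5R)-5-[(1S)-1-acetoxypentadecyl]-4,5-dihydroxycyclopent-2-en-1-one, via tris(trimethylsilyl) enol ether 19 (not isolated), via bis(trimethylsilyl) enone 20 (not isolated)
Conditions: TMSOTf (3.5 equiv), Et3N, CH2Cl2, 0 °C; volatiles removed; Pd(OAc)2 (1.1 equiv), MeCN, rt; then 1 M HCl, THF, 0 °C
Reagents that add atoms: none
Why: Saegusa–Ito oxidation: TMSOTf/Et3N masks both hydroxyls and forms the only possible enol ether (toward C2, since C5 is quaternary), Pd(II) β-hydride elimination gives the enone, and dilute acid removes the TMS ethers without touching the acetate or any stereocentre.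

**Compound list**
1 | (R)-4-hydroxycyclopent-2-en-1-one | O=C1C=C[C@H](O)C1 | starting material
2 | (R)-4-(benzyloxy)cyclopent-2-en-1-one | O=C1C=C[C@H](OCc2ccccc2)C1 | intermediate
3 | sodium (3S)-3-(benzyloxy)cyclopenta-1,4-dien-1-olate (not isolated) | [Na+].[O-]C1=C[C@@H](OCc2ccccc2)C=C1 | intermediate
4 | (4S,5R)-4-(benzyloxy)-5-hydroxycyclopent-2-en-1-one (trans) | O[C@H]1C(=O)C=C[C@@H]1OCc1ccccc1 | intermediate
5 | (4S,5R)-4,5-bis(benzyloxy)cyclopent-2-en-1-one (trans) | c1ccccc1CO[C@H]1C(=O)C=C[C@@H]1OCc1ccccc1 | intermediate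
6 | 1-bromoheptane | CCCCCCCBr | starting material
7 | 7-bromohept-1-ene | C=CCCCCCBr | starting material
8 | heptylmagnesium bromide (not isolated) | CCCCCCC[Mg]Br | intermediate
9 | tetradec-1-ene | C=CCCCCCCCCCCCC | intermediate
10 | (E)-but-2-enal (crotonaldehyde) | C/C=C/C=O | starting material
11 | (E)-pentadec-2-enal | CCCCCCCCCCCC/C=C/C=O | intermediate
12 | acetic anhydride | CC(=O)OC(C)=O | starting material
13 | (E)-pentadec-2-ene-1,1-diyl diacetate | CCCCCCCCCCCC/C=C/C(OC(C)=O)OC(C)=O | intermediate
14 | lithium (3S)-2,3-bis(benzyloxy)cyclopenta-1,4-dien-1-olate (not isolated) | [Li+].[O-]C1=C(OCc2ccccc2)[C@@H](OCc2ccccc2)C=C1 | intermediate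
15 | chlorozinc (3S)-2,3-bis(benzyloxy)cyclopenta-1,4-dien-1-olate (not isolated) | Cl[Zn]OC1=C(OCc2ccccc2)[C@@H](OCc2ccccc2)C=C1 | intermediate
16 | (4S,5R)-5-[(1S,2E)-1-acetoxypentadec-2-en-1-yl]-4,5-bis(benzyloxy)cyclopent-2-en-1-one (benzyloxy groups cis, side chain trans to the C4 oxygen) | CCCCCCCCCCCC/C=C/[C@H](OC(C)=O)[C@@]1(OCc2ccccc2)C(=O)C=C[C@@H]1OCc1ccccc1 | intermediate
17 | (2R,3S)-2-[(1S)-1-acetoxypentadecyl]-2,3-bis(benzyloxy)cyclopentan-1-one (not isolated) | CCCCCCCCCCCCCC[C@H](OC(C)=O)[C@@]1(OCc2ccccc2)C(=O)CC[C@@H]1OCc1ccccc1 | intermediate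
18 | (2R,3S)-2-[(1S)-1-acetoxypentadecyl]-2,3-dihydroxycyclopentan-1-one (cis-diol) | CCCCCCCCCCCCCC[C@H](OC(C)=O)[C@@]1(O)C(=O)CC[C@@H]1O | intermediate
19 | (1S)-1-[(1S,5S)-1,2,5-tris(trimethylsilyloxy)cyclopent-2-en-1-yl]pentadecyl acetate (not isolated) | CCCCCCCCCCCCCC[C@H](OC(C)=O)[C@@]1(O[Si](C)(C)C)C(O[Si](C)(C)C)=CC[C@@H]1O[Si](C)(C)C | intermediate
20 | (4S,5S)-5-[(1S)-1-acetoxypentadecyl]-4,5-bis(trimethylsilyloxy)cyclopent-2-en-1-one (not isolated) | CCCCCCCCCCCCCC[C@H](OC(C)=O)[C@@]1(O[Si](C)(C)C)C(=O)C=C[C@@H]1O[Si](C)(C)C | intermediate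
21 | (4S,5R)-5-[(1S)-1-acetoxypentadecyl]-4,5-dihydroxycyclopent-2-en-1-one | CCCCCCCCCCCCCC[C@H](OC(C)=O)[C@@]1(O)C(=O)C=C[C@@H]1O | target

(The descriptor changes at the ring carbons between 2, 4, 16, 20 and 21 come from CIP priorities only; the spatial arrangement at C4 is that of 1 throughout, and at C5 that set in step 7.)

**Totals**
Total step count: 9.
Longest linear sequence: 6 steps (1→2→3→7→8→9, or equally 4→5→6→7→8→9); 6/9 = two thirds.

**Three steps most likely to fail**

Step 7 (the proposed new alkylation). The main risks are: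
- acetyl transfer from the acylal to the enolate;
- β-elimination of the C4 benzyloxide from the dienolate;
- attack at the alkyl-bearing allyl terminus;
- a mismatched pairing between the substrate-controlled C5 face and the ligand-controlled C1′ sense.

The fallback uses known chemistry, sets out from 9 and 5 and returns at 18. Linear-selective hydroformylation of 9 (Rh(acac)(CO)2, BiPhePhos, CO/H2, toluene, 80 °C) gives pentadecanal F1. The lithium dienolate 14 (LiHMDS, THF, −78 °C) adds to F1 through a closed Zimmerman–Traxler transition state, anti to the C4 benzyloxy group. Because the C5 benzyloxy group is cis to OLi in the ring enolate, the 5-O/1′-O relationship is syn, which is the 1′S configuration of the target. This gives (4S,5S)-4,5-bis(benzyloxy)-5-[(1S)-1-hydroxypentadecyl]cyclopent-2-en-1-one F2. Acetylation (Ac2O, DMAP, Et3N, 0 °C) gives (4S,5S)-5-[(1S)-1-acetoxypentadecyl]-4,5-bis(benzyloxy)cyclopent-2-en-1-one F3. F3 has no allylic acetate, so one hydrogenation (H2, Pd(OH)2/C, EtOAc–EtOH) saturates the ring alkene and removes both benzyl groups to give 18.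

Step 8 (hydrogenation/hydrogenolysis). The risks are hydrogenolysis of the allylic acetate before the chain alkene is saturated, and over-reduction of the ketone on Pt. The fallback sets out from 16 and returns at 18. Both C=C bonds are reduced without a metal by diimide (2-nitrobenzenesulfonylhydrazide, Et3N, CH2Cl2, rt), which cannot form π-allyl species. The product is 17, now isolated. Its benzyl ethers are then cleaved with H2 and Pd(OH)2/C to give 18. This makes no new compound (F0).

Step 9 (Saegusa desaturation with transient silylation). The risks are incomplete silylation of the tertiary hydroxyl, acetyl migration to a free hydroxyl, and silyl ketene acetal formation at the acetate. The fallback sets out from 18 and returns at 21. The cis-diol is tied up with 2,2-dimethoxypropane and PPTS as the acetonide of 18, (1S)-1-[(3aR,6aS)-2,2-dimethyl-4-oxohexahydrocyclopenta[d][1,3]dioxol-3a-yl]pentadecyl acetate F4. Metal-free dehydrogenation with IBX and 4-methoxypyridine N-oxide (DMSO, rt) gives the acetonide of 21, (1S)-1-[(3aS,6aS)-2,2-dimethyl-4-oxo-4,6a-dihydro-3aH-cyclopenta[d][1,3]dioxol-3a-yl]pentadecyl acetate F5. Aqueous TFA (9:1, 0 °C) then releases 21.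

**Further compounds**
F1 | step 7 | pentadecanal | CCCCCCCCCCCCCCC=O
F2 | step 7 | (4S,5S)-4,5-bis(benzyloxy)-5-[(1S)-1-hydroxypentadecyl]cyclopent-2-en-1-one | CCCCCCCCCCCCCC[C@H](O)[C@@]1(OCc2ccccc2)C(=O)C=C[C@@H]1OCc1ccccc1
F3 | step 7 | (4S,5S)-5-[(1S)-1-acetoxypentadecyl]-4,5-bis(benzyloxy)cyclopent-2-en-1-one | CCCCCCCCCCCCCC[C@H](OC(C)=O)[C@@]1(OCc2ccccc2)C(=O)C=C[C@@H]1OCc1ccccc1
F0 | step 8 | none | none
F4 | step 9 | acetonide of 18, (1S)-1-[(3aR,6aS)-2,2-dimethyl-4-oxohexahydrocyclopenta[d][1,3]dioxol-3a-yl]pentadecyl acetate | CCCCCCCCCCCCCC[C@H](OC(C)=O)[C@@]1(OC(C)(C)O2)C(=O)CC[C@@H]12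
F5 | step 9 | acetonide of 21, (1S)-1-[(3aS,6aS)-2,2-dimethyl-4-oxo-4,6a-dihydro-3aH-cyclopenta[d][1,3]dioxol-3a-yl]pentadecyl acetate | CCCCCCCCCCCCCC[C@H](OC(C)=O)[C@@]1(OC(C)(C)O2)C(=O)C=C[C@@H]12
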